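**Retrosynthetic overview**
1. Key disconnection: the bond between the CH of the E-1,2-disubstituted alkene and the tertiary carbinol carbon. This gives alkenylboronic ester 14 (C12 furan half) and the lithiated (S)-secondary 2,4,6-triisopropylbenzoate 24 (C10 half). They are joined in one flask by lithiation–borylation, 1,2-metallate shift and C–B oxidation.
2. Enabling feature: this carbinol carbon carries OH, CH3, CH2 and an sp2 CH, so it is the oxidised form of a tertiary allylic boronic ester. The OH marks where boron sat, the small CH3 allows deprotonation of the parent methyl carbinol ester, and the sp2 CH migrates fast. The hard CH3/CH2 face problem is replaced by stereospecific transfer from a purchased secondary alcohol.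
3. Second feature: the lactone C=O carbon, the quaternary carbon bearing the ring oxygen, and the adjacent CHOH fold, one oxidation level lower, into a 2,7-dioxabicyclo[2.2.1]heptane acetal with no foreign protecting group. It arises from a Shi epoxide by anti opening at the quaternary carbon (as in the presumed biogenesis of the hydroxy lactone) and resists sBuLi.
4. Both E-trisubstituted alkenes come from carboalumination/iodination plus B-alkyl Suzuki coupling. The skipped diene comes from allyl–alkynyl coupling and alkyne hydroboration.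
5. Ring order: furan purchased; oxirane (step 11); oxolane and 1,3-dioxolane rings of the cage together (step 13); dioxolane ring opened (step 15); oxolane ring oxidised to the γ-lactone (step 16).

Key step: step 14

Remark on the chemistry: lactol 29 (and F11–F13) is configurationally labile or irrelevant at the hemiacetal carbon, so that centre is drawn without a descriptor. Compound 29 is assumed to be a ring–chain mixture and is drawn as its five-membered form.

**Step 1**
Reactants: 1 furan-3-carbaldehyde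
Product: 2 3-ethenylfuran
Conditions: Ph3PCH3Br, KOtBu, Et2O, 0 °C to rt; filtered, carried on as a dried solution
Reagents that add atoms: methyltriphenylphosphonium bromide, C[P+](c1ccccc1)(c1ccccc1)c1ccccc1.[Br-]
Why: Wittig methylenation of a non-enolisable heteroaryl aldehyde; no stereocentre is formed, and keeping the volatile diene-like product in solution should avoid polymerisation.

**Step 2**
Reactants: 3 prop-2-yn-1-ol
Product: 5 (2E)-3-iodo-2-methylprop-2-en-1-ol, via alkenylalane 4 (not isolated)
Conditions: Me3Al (3 equiv), Cp2ZrCl2 (25 mol %), CH2Cl2, 0 °C to rt; then I2, THF, −30 °C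
Reagents that add atoms: trimethylaluminium, C[Al](C)C; iodine, II
Why: Negishi zirconium-catalysed syn-carboalumination puts CH3 on the internal and Al on the terminal alkyne carbon, and iodinolysis with retention fixes the E-alkenyl iodide.

**Step 3**
Reactants: 2 3-ethenylfuran; 5 (2E)-3-iodo-2-methylprop-2-en-1-ol
Product: 7 (2E)-5-(furan-3-yl)-2-methylpent-2-en-1-ol, via B-alkylborane 6 (not isolated)
Conditions: 9-BBN, THF, 0 °C to rt; then 5, PdCl2(dppf) (5 mol %), 3 M aq NaOH, THF, 50 °C
Reagents that add atoms: none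
Why: Anti-Markovnikov hydroboration of the vinyl group followed by B-alkyl Suzuki–Miyaura coupling, which retains the alkenyl iodide geometry and so delivers the E-trisubstituted alkene.

**Step 4**
Reactants: 7 (2E)-5-(furan-3-yl)-2-methylpent-2-en-1-ol
Product: 8 3-[(3E)-5-bromo-4-methylpent-3-en-1-yl]furan
Conditions: CBr4, PPh3, CH2Cl2, −20 to 0 °C
Reagents that add atoms: tetrabromomethane, BrC(Br)(Br)Br
Why: Appel bromination of a primary allylic alcohol runs under neutral conditions that spare the furan and should not shift or isomerise the double bond.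

**Step 5**
Reactants: 8 3-[(3E)-5-bromo-4-methylpent-3-en-1-yl]furan; 9 ethynyl(trimethyl)silane
Product: 11 [(4E)-7-(furan-3-yl)-4-methylhept-4-en-1-yn-1-yl](trimethyl)silane, via alkynylmagnesium bromide 10 (not isolated)
Conditions: 9, EtMgBr, THF, 0 °C to rt; CuI (10 mol %), then 8, THF, rt to 45 °C
Reagents that add atoms: none
Why: Copper-catalysed SN2 coupling of an alkynyl Grignard reagent with a primary allylic bromide gives the skipped enyne, and the silyl cap keeps the product from being deprotonated and isomerised.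

**Step 6**
Reactants: 11 [(4E)-7-(furan-3-yl)-4-methylhept-4-en-1-yn-1-yl](trimethyl)silane
Product: 12 3-[(3E)-4-methylhept-3-en-6-yn-1-yl]furan
Conditions: K2CO3 (0.3 equiv), MeOH, 0 °C to rt
Reagents that add atoms: none
Why: Base-catalysed methanolysis of the C(sp)–Si bond (protodesilylation) is mild enough that the doubly activated CH2 should not isomerise to an allene or a conjugated enyne.

**Step 7**
Reactants: 12 3-[(3E)-4-methylhept-3-en-6-yn-1-yl]furan
Product: 14 2-[(1E,4E)-7-(furan-3-yl)-4-methylhepta-1,4-dien-1-yl]-5,5-dimethyl-1,3,2-dioxaborinane, via catechol boronic ester 13 (not isolated)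
Conditions: catecholborane (1.1 equiv), Cy2BH (5 mol %), THF, rt; then 2,2-dimethylpropane-1,3-diol, rt
Reagents that add atoms: catecholborane, [H]B1Oc2ccccc2O1; 2,2-dimethylpropane-1,3-diol, OCC(C)(C)CO
Why: Dialkylborane-catalysed syn-hydroboration selects the terminal alkyne over the trisubstituted alkene and places boron on the terminal carbon (E-alkenylboron), and transesterification installs the unhindered diol needed in step 14.

**Step 8**
Reactants: 15 pent-4-yn-1-ol
Product: 17 (4E)-5-iodo-4-methylpent-4-en-1-ol, via alkenylalane 16 (not isolated)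
Conditions: Me3Al (3 equiv), Cp2ZrCl2 (25 mol %), CH2Cl2, 0 °C to rt; then I2, THF, −30 °C
Reagents that add atoms: trimethylaluminium, C[Al](C)C; iodine, II
Why: Negishi syn-carboalumination and iodinolysis with retention, as in step 2, set the E geometry of the second trisubstituted alkene.

**Step 9**
Reactants: 18 (2S)-but-3-en-2-ol
Product: 19 (2S)-but-3-en-2-yl 2,4,6-triisopropylbenzoate
Conditions: NaH, THF, 0 °C; 2,4,6-iPr3C6H2COCl, 0 to 50 °C
Reagents that add atoms: 2,4,6-triisopropylbenzoyl chloride, CC(C)c1cc(C(C)C)c(C(Cl)=O)c(C(C)C)c1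
Why: O-acylation of the sodium alkoxide by the hindered aroyl chloride leaves the C–O bond, and hence the purchased (S) centre, untouched.

**Step 10**
Reactants: 19 (2S)-but-3-en-2-yl 2,4,6-triisopropylbenzoate; 17 (4E)-5-iodo-4-methylpent-4-en-1-ol
Product: 21 (2S,5E)-9-hydroxy-6-methylnon-5-en-2-yl 2,4,6-triisopropylbenzoate, via B-alkylborane 20 (not isolated)
Conditions: 9-BBN, THF, 0 °C to rt; then 17, PdCl2(dppf) (5 mol %), 3 M aq NaOH, THF, 50 °C
Reagents that add atoms: none
Why: Terminal hydroboration puts boron gamma to the ester oxygen (no beta-elimination), B-alkyl Suzuki–Miyaura coupling keeps the E geometry, and the shielded ester should resist aqueous NaOH.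

**Step 11**
Reactants: 21 (2S,5E)-9-hydroxy-6-methylnon-5-en-2-yl 2,4,6-triisopropylbenzoate
Product: 22 (2S)-4-[(2R,3R)-3-(3-hydroxypropyl)-3-methyloxiran-2-yl]butan-2-yl 2,4,6-triisopropylbenzoate
Conditions: D-fructose-derived ketone (1,2:4,5-di-O-isopropylidene-β-D-erythro-hexo-2,3-diulo-2,6-pyranose, 30 mol %), 2KHSO5·KHSO4·K2SO4, K2CO3, Bu4NHSO4 (cat.), MeCN–CH2(OMe)2 / aq Na2B4O7–Na2EDTA buffer, 0 °C
Reagents that add atoms: potassium peroxymonosulfate, [K+].OOS(=O)(=O)[O-]
Why: Shi epoxidation, in which the chiral dioxirane meets the only alkene (E-trisubstituted) through the spiro transition state and should give the (R,R)-epoxide under reagent control, setting the future CHOH carbon and, before inversion, the quaternary carbon.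

**Step 12**
Reactants: 22 (2S)-4-[(2R,3R)-3-(3-hydroxypropyl)-3-methyloxiran-2-yl]butan-2-yl 2,4,6-triisopropylbenzoate
Product: 23 (2S)-4-[(2R,3R)-3-methyl-3-(3-oxopropyl)oxiran-2-yl]butan-2-yl 2,4,6-triisopropylbenzoate
Conditions: (nPr4N)RuO4 (5 mol %), N-methylmorpholine N-oxide, 4 Å MS, CH2Cl2, 0 °C to rt
Reagents that add atoms: none
Why: Ley–Griffith oxidation is neutral and anhydrous, so the primary alcohol should reach the aldehyde without acid-induced opening of the epoxide.

**Step 13**
Reactants: 23 (2S)-4-[(2R,3R)-3-methyl-3-(3-oxopropyl)oxiran-2-yl]butan-2-yl 2,4,6-triisopropylbenzoate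
Product: 24 (2S)-4-[(1R,3R,4S)-4-methyl-2,7-dioxabicyclo[2.2.1]heptan-3-yl]butan-2-yl 2,4,6-triisopropylbenzoate
Conditions: BF3·OEt2 (10 mol %), CH2Cl2, −78 to −40 °C; Et3N quench
Reagents that add atoms: none
Why: Lewis-acid-catalysed epoxy carbonyl to bicyclic acetal rearrangement, in which the aldehyde oxygen opens the activated epoxide 5-exo at the more substituted carbon from the rear (inversion, R to S) and the freed alkoxide caps the oxocarbenium ion, the acetal carbon configuration being dictated by the cage.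

**Step 14**
Reactants: 24 (2S)-4-[(1R,3R,4S)-4-methyl-2,7-dioxabicyclo[2.2.1]heptan-3-yl]butan-2-yl 2,4,6-triisopropylbenzoate; 14 2-[(1E,4E)-7-(furan-3-yl)-4-methylhepta-1,4-dien-1-yl]-5,5-dimethyl-1,3,2-dioxaborinane
Product: 28 (3S,4E,7E)-10-(furan-3-yl)-3,7-dimethyl-1-[(1R,3R,4S)-4-methyl-2,7-dioxabicyclo[2.2.1]heptan-3-yl]deca-4,7-dien-3-ol, via organolithium 25 (not isolated), via boronate complex 26 (not isolated), via tertiary boronic ester 27 (not isolated)
Conditions: sBuLi (1.6 equiv), TMEDA (6 equiv), cyclopentyl methyl ether, −60 °C, 2 h; 14 (1.5 equiv), −60 °C, 1 h, then to 40 °C, 12 h; then THF, 2 M aq NaOH, 30 % H2O2, 0 °C to rt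
Reagents that add atoms: hydrogen peroxide, OO
Why: The carbonyl oxygen of the hindered benzoate holds sBuLi·TMEDA at the one C–H that is alpha to an acyloxy group, so 24 is deprotonated with retention to the configurationally stable tertiary organolithium 25, which attacks the vacant boron orbital of 14 with retention to give boronate complex 26; on warming the alkenyl carbon shifts from boron to carbon antiperiplanar to the departing benzoate (1,2-metallate rearrangement, inversion at carbon), forging the bond between the alkene CH and the future carbinol carbon, and alkaline H2O2 then exchanges boron for OH with retention. The closest known reaction type is the lithiation–borylation–oxidation of unactivated secondary dialkyl 2,4,6-triisopropylbenzoates with neopentyl glycol boronic esters to tertiary alcohols, together with the use of alkenylboronic esters as migrating partners for lithiated carbamates. No ring is closed in this step. The single new stereocentre is controlled only by the (S) centre of 24 through the retention–retention–inversion–retention sequence, which maps the (S)-ester onto the (S)-carbinol and makes CH3 versus CH2 face discrimination unnecessary, and the E geometry of 14 is kept because the migrating sp2 carbon retains its configuration. The step needs attack at boron to outrun proton transfer from the furan alpha C–H and the doubly allylic CH2 of 14, which the unhindered, Lewis acidic six-membered boronic ester at −60 °C should secure, and it needs carbon rather than oxygen migration, which the high migratory aptitude of an sp2 carbon favours. The acetal cage offers neither an electrophilic carbonyl to sBuLi nor an aldehyde to the allylic boronic ester 27, so 27 should survive until it is oxidised.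

**Step 15**
Reactants: 28 (3S,4E,7E)-10-(furan-3-yl)-3,7-dimethyl-1-[(1R,3R,4S)-4-methyl-2,7-dioxabicyclo[2.2.1]heptan-3-yl]deca-4,7-dien-3-ol
Product: 29 (5S)-5-[(1R,4S,5E,8E)-11-(furan-3-yl)-1,4-dihydroxy-4,8-dimethylundeca-5,8-dien-1-yl]-5-methyloxolan-2-ol
Conditions: AcOH–THF–H2O (3:1:1), rt
Reagents that add atoms: water, O
Why: Strain-assisted acetal hydrolysis under weak acid should be faster than ionisation of the tertiary allylic alcohol, and it breaks only C–O bonds at the acetal carbon, so no stereocentre of the target is touched.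

**Step 16**
Reactants: 29 (5S)-5-[(1R,4S,5E,8E)-11-(furan-3-yl)-1,4-dihydroxy-4,8-dimethylundeca-5,8-dien-1-yl]-5-methyloxolan-2-ol
Product: 30 (5S)-5-[(1R,4S,5E,8E)-11-(furan-3-yl)-1,4-dihydroxy-4,8-dimethylundeca-5,8-dien-1-yl]-5-methyloxolan-2-one (CNP0151262.1)
Conditions: Ag2CO3 on Celite (excess), toluene, 80 °C
Reagents that add atoms: none
Why: Fétizon oxidation takes lactols much faster than the hindered secondary alcohol and cannot touch the tertiary one, and any six-membered lactone arising from the ring–chain tautomer of 29 should relax by acyl migration on the hot, mildly basic surface to the more stable five-membered lactone.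

**Compound list**
1 | furan-3-carbaldehyde | O=Cc1ccoc1 | starting material
2 | 3-ethenylfuran | C=Cc1ccoc1 | intermediate
3 | prop-2-yn-1-ol | C#CCO | starting material
4 | dimethylaluminium (2E)-3-(dimethylalumanyl)-2-methylprop-2-en-1-olate | C[Al](C)/C=C(\C)CO[Al](C)C | intermediate
5 | (2E)-3-iodo-2-methylprop-2-en-1-ol | I/C=C(\C)CO | intermediate
6 | 9-[2-(furan-3-yl)ethyl]-9-borabicyclo[3.3.1]nonane | c1cc(CCB2C3CCCC2CCC3)co1 | intermediate
7 | (2E)-5-(furan-3-yl)-2-methylpent-2-en-1-ol | C/C(=C\CCc1ccoc1)CO | intermediate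
8 | 3-[(3E)-5-bromo-4-methylpent-3-en-1-yl]furan | C/C(=C\CCc1ccoc1)CBr | intermediate
9 | ethynyl(trimethyl)silane | C#C[Si](C)(C)C | starting material
10 | [(trimethylsilyl)ethynyl]magnesium bromide | C[Si](C)(C)C#C[Mg]Br | intermediate
11 | [(4E)-7-(furan-3-yl)-4-methylhept-4-en-1-yn-1-yl](trimethyl)silane | C/C(=C\CCc1ccoc1)CC#C[Si](C)(C)C | intermediate
12 | 3-[(3E)-4-methylhept-3-en-6-yn-1-yl]furan | C/C(=C\CCc1ccoc1)CC#C | intermediate
13 | 2-[(1E,4E)-7-(furan-3-yl)-4-methylhepta-1,4-dien-1-yl]-1,3,2-benzodioxaborole | C/C(=C\CCc1ccoc1)C/C=C/B1Oc2ccccc2O1 | intermediate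
14 | 2-[(1E,4E)-7-(furan-3-yl)-4-methylhepta-1,4-dien-1-yl]-5,5-dimethyl-1,3,2-dioxaborinane | C/C(=C\CCc1ccoc1)C/C=C/B1OCC(C)(C)CO1 | intermediate
15 | pent-4-yn-1-ol | C#CCCCO | starting material
16 | dimethylaluminium (4E)-5-(dimethylalumanyl)-4-methylpent-4-en-1-olate | C[Al](C)/C=C(\C)CCCO[Al](C)C | intermediate
17 | (4E)-5-iodo-4-methylpent-4-en-1-ol | I/C=C(\C)CCCO | intermediate
18 | (2S)-but-3-en-2-ol | C[C@H](O)C=C | starting material
19 | (2S)-but-3-en-2-yl 2,4,6-triisopropylbenzoate | C[C@H](OC(=O)c1c(C(C)C)cc(C(C)C)cc1C(C)C)C=C | intermediate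
20 | (2S)-4-(9-borabicyclo[3.3.1]nonan-9-yl)butan-2-yl 2,4,6-triisopropylbenzoate | C[C@H](OC(=O)c1c(C(C)C)cc(C(C)C)cc1C(C)C)CCB2C3CCCC2CCC3 | intermediate
21 | (2S,5E)-9-hydroxy-6-methylnon-5-en-2-yl 2,4,6-triisopropylbenzoate | C[C@H](OC(=O)c1c(C(C)C)cc(C(C)C)cc1C(C)C)CC/C=C(\C)CCCO | intermediate
22 | (2S)-4-[(2R,3R)-3-(3-hydroxypropyl)-3-methyloxiran-2-yl]butan-2-yl 2,4,6-triisopropylbenzoate | C[C@H](OC(=O)c1c(C(C)C)cc(C(C)C)cc1C(C)C)CC[C@H]2O[C@]2(C)CCCO | intermediate
23 | (2S)-4-[(2R,3R)-3-methyl-3-(3-oxopropyl)oxiran-2-yl]butan-2-yl 2,4,6-triisopropylbenzoate | C[C@H](OC(=O)c1c(C(C)C)cc(C(C)C)cc1C(C)C)CC[C@H]2O[C@]2(C)CCC=O | intermediate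
24 | (2S)-4-[(1R,3R,4S)-4-methyl-2,7-dioxabicyclo[2.2.1]heptan-3-yl]butan-2-yl 2,4,6-triisopropylbenzoate (side chain endo on the cage) | C[C@H](OC(=O)c1c(C(C)C)cc(C(C)C)cc1C(C)C)CC[C@H]2O[C@H]3CC[C@]2(C)O3 | intermediate
25 | tertiary organolithium: 24 with Li in the place of the carbinol H | C[C@]([Li])(OC(=O)c1c(C(C)C)cc(C(C)C)cc1C(C)C)CC[C@H]2O[C@H]3CC[C@]2(C)O3 | intermediate
26 | lithium boronate complex: boron of 14 bound to the carbanion carbon of 25 in the place of Li | [Li+].C[C@]([B-]4(OCC(C)(C)CO4)/C=C/C/C(C)=C/CCc5ccoc5)(OC(=O)c1c(C(C)C)cc(C(C)C)cc1C(C)C)CC[C@H]2O[C@H]3CC[C@]2(C)O3 | intermediate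
27 | tertiary allylic boronic ester: 28 with the 5,5-dimethyl-1,3,2-dioxaborinan-2-yl group in the place of OH | C/C(=C\CCc1ccoc1)C/C=C/[C@@](C)(B2OCC(C)(C)CO2)CC[C@H]3O[C@H]4CC[C@]3(C)O4 | intermediate
28 | (3S,4E,7E)-10-(furan-3-yl)-3,7-dimethyl-1-[(1R,3R,4S)-4-methyl-2,7-dioxabicyclo[2.2.1]heptan-3-yl]deca-4,7-dien-3-ol | C/C(=C\CCc1ccoc1)C/C=C/[C@@](C)(O)CC[C@H]2O[C@H]3CC[C@]2(C)O3 | intermediate
29 | (5S)-5-[(1R,4S,5E,8E)-11-(furan-3-yl)-1,4-dihydroxy-4,8-dimethylundeca-5,8-dien-1-yl]-5-methyloxolan-2-ol | C/C(=C\CCc1ccoc1)C/C=C/[C@@](C)(O)CC[C@@H](O)[C@]1(C)CCC(O)O1 | intermediate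
30 | (5S)-5-[(1R,4S,5E,8E)-11-(furan-3-yl)-1,4-dihydroxy-4,8-dimethylundeca-5,8-dien-1-yl]-5-methyloxolan-2-one | C/C(=C\CCc1ccoc1)C/C=C/[C@@](C)(O)CC[C@@H](O)[C@]1(C)CCC(=O)O1 | target

**Total step count:** 16
**Longest linear sequence:** 9 (steps 1, 3, 4, 5, 6, 7, 14, 15, 16)

**Steps most likely to fail**

**Step 14.** Deprotonation of the hindered ester may be slow or incomplete. Proton transfer from the doubly allylic CH2 or the furan of 14 to 25 may compete with attack at boron, and boronate formation may reverse before migration.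

The fallback reverses the polarity (carbonyl addition instead of a 1,2-metallate shift). It sets out from 24 and 12 and comes back at 28.
- LiAlH4 in refluxing THF cleaves 24 to the secondary alcohol F1.
- (nPr4N)RuO4 with N-methylmorpholine N-oxide turns F1 into the methyl ketone F2.
- Cp2Zr(H)Cl hydrozirconates 12 to the E-alkenylzirconocene chloride F3.
- Me2Zn transmetallates F3 to the alkenyl(methyl)zinc F4.
- F4 is added to F2 under Ti(OiPr)4 and a trans-cyclohexane-1,2-diamine-derived bis(sulfonamide) diol ligand (catalytic asymmetric alkenylation of ketones). The ligand enantiomer is chosen for the (S)-carbinol, and the minor epimer is removed by chromatography.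

**Step 13.** A 1,2-hydride shift to a ketone may compete with cage closure. So may attack at the secondary epoxide carbon (which would erode the configuration) or intermolecular acetal formation.

The fallback separates the C–O bond formation from the masking and replaces the cage by silyl ethers. It sets out from 23 and comes back at 30.
- Pinnick oxidation (NaClO2, NaH2PO4, 2-methylbut-2-ene) gives the epoxy acid F5.
- Catalytic camphorsulfonic acid closes the hydroxy lactone F6 by 5-exo opening at the quaternary carbon with inversion.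
- LiBH4 reduces only the lactone, giving the triol F7.
- Et3SiOTf with 2,6-lutidine gives the tris(triethylsilyl) ether F8.
- The conditions of step 14 with 14 give the tertiary alcohol F9.
- Bu4NF frees the tetraol F10.
- TEMPO with PhI(OAc)2 oxidises the primary alcohol and then the resulting lactol to 30.

**Step 15.** Ionisation of the tertiary allylic alcohol (allylic transposition, dehydration to a triene) or acid damage to the furan may proceed at a rate comparable to acetal hydrolysis.

The fallback exchanges the acid-labile cage for fluoride-labile groups before the fragments are joined. It sets out from 24 and comes back at 29.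
- 1 M HCl in THF opens the cage of the robust 24 to the lactol F11.
- tBuMe2SiCl with imidazole gives the bis(silyl) ether F12.
- The conditions of step 14 with 14 give the tertiary alcohol F13.
- Bu4NF buffered with AcOH removes both silyl groups without any acid step after the allylic alcohol exists.

**Further compounds**
F1 | step 14 | (2S)-4-[(1R,3R,4S)-4-methyl-2,7-dioxabicyclo[2.2.1]heptan-3-yl]butan-2-ol | C[C@H](O)CC[C@H]1O[C@H]2CC[C@]1(C)O2
F2 | step 14 | 4-[(1R,3R,4S)-4-methyl-2,7-dioxabicyclo[2.2.1]heptan-3-yl]butan-2-one | CC(=O)CC[C@H]1O[C@H]2CC[C@]1(C)O2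
F3 | step 14 | chlorido[(1E,4E)-7-(furan-3-yl)-4-methylhepta-1,4-dien-1-yl]bis(cyclopentadienyl)zirconium | C/C(=C\CCc1ccoc1)C/C=C/[Zr](Cl)(C1C=CC=C1)C1C=CC=C1
F4 | step 14 | [(1E,4E)-7-(furan-3-yl)-4-methylhepta-1,4-dien-1-yl](methyl)zinc | C/C(=C\CCc1ccoc1)C/C=C/[Zn]C
F5 | step 13 | 3-[(2R,3R)-2-methyl-3-{(3S)-3-[(2,4,6-triisopropylbenzoyl)oxy]butyl}oxiran-2-yl]propanoic acid | C[C@H](OC(=O)c1c(C(C)C)cc(C(C)C)cc1C(C)C)CC[C@H]2O[C@]2(C)CCC(=O)O
F6 | step 13 | (2S,5R)-5-hydroxy-5-[(2S)-2-methyl-5-oxooxolan-2-yl]pentan-2-yl 2,4,6-triisopropylbenzoate | C[C@H](OC(=O)c1c(C(C)C)cc(C(C)C)cc1C(C)C)CC[C@@H](O)[C@]2(C)CCC(=O)O2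
F7 | step 13 | (2S,5R,6S)-5,6,9-trihydroxy-6-methylnonan-2-yl 2,4,6-triisopropylbenzoate | C[C@H](OC(=O)c1c(C(C)C)cc(C(C)C)cc1C(C)C)CC[C@@H](O)[C@@](C)(O)CCCO
F8 | step 13 | (2S,5R,6S)-6-methyl-5,6,9-tris[(triethylsilyl)oxy]nonan-2-yl 2,4,6-triisopropylbenzoate | C[C@H](OC(=O)c1c(C(C)C)cc(C(C)C)cc1C(C)C)CC[C@@H](O[Si](CC)(CC)CC)[C@@](C)(O[Si](CC)(CC)CC)CCCO[Si](CC)(CC)CC
F9 | step 13 | (2E,5E,7S,10R,11S)-1-(furan-3-yl)-4,7,11-trimethyl-10,11,14-tris[(triethylsilyl)oxy]tetradeca-2... written from the furan end as (3E,6E,8S,11R,12S)-1-(furan-3-yl)-4,8,12-trimethyl-11,12,15-tris[(triethylsilyl)oxy]pentadeca-3,6-dien-8-ol | C/C(=C\CCc1ccoc1)C/C=C/[C@@](C)(O)CC[C@@H](O[Si](CC)(CC)CC)[C@@](C)(O[Si](CC)(CC)CC)CCCO[Si](CC)(CC)CC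
F10 | step 13 | (4S,5R,8S,9E,12E)-15-(furan-3-yl)-4,8,12-trimethylpentadeca-9,12-diene-1,4,5,8-tetrol | C/C(=C\CCc1ccoc1)C/C=C/[C@@](C)(O)CC[C@@H](O)[C@@](C)(O)CCCO
F11 | step 15 | (2S,5R)-5-hydroxy-5-[(2S)-5-hydroxy-2-methyloxolan-2-yl]pentan-2-yl 2,4,6-triisopropylbenzoate | C[C@H](OC(=O)c1c(C(C)C)cc(C(C)C)cc1C(C)C)CC[C@@H](O)[C@]2(C)CCC(O)O2
F12 | step 15 | (2S,5R)-5-[(tert-butyldimethylsilyl)oxy]-5-{(2S)-5-[(tert-butyldimethylsilyl)oxy]-2-methyloxolan-2-yl}pentan-2-yl 2,4,6-triisopropylbenzoate | C[C@H](OC(=O)c1c(C(C)C)cc(C(C)C)cc1C(C)C)CC[C@@H](O[Si](C)(C)C(C)(C)C)[C@]2(C)CCC(O[Si](C)(C)C(C)(C)C)O2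
F13 | step 15 | (1R,4S,5E,8E)-1-[(tert-butyldimethylsilyl)oxy]-1-{(2S)-5-[(tert-butyldimethylsilyl)oxy]-2-methyloxolan-2-yl}-11-(furan-3-yl)-4,8-dimethylundeca-5,8-dien-4-ol | C/C(=C\CCc1ccoc1)C/C=C/[C@@](C)(O)CC[C@@H](O[Si](C)(C)C(C)(C)C)[C@]1(C)CCC(O[Si](C)(C)C(C)(C)C)O1
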